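Diaporindene H is cut at the C3–C3a bond of its indane (numbered from the diaryl methine, C1). Two features are exploited: the ring-fusion carbon C3a of ring A lies para to the C6 hydroxyl, and C3–C2=CMe2 is an allyl unit. Ionisation of a tertiary allylic alcohol by zerovalent palladium and attack of C3a on the CH2 terminus of the resulting π-allyl closes the cyclopentane and sets the isopropylidene in one operation. The precursor is a diaryl methine with C1 already configured, a free ring-A phenol, a C7 bromine that blocks the other ortho carbon and later becomes the aldehyde, and the 2-methylbut-3-en-2-ol unit.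

Key step: step 13

Remark: the indane is numbered C1 (diaryl methine), C2 (alkylidene carbon), C3 (CH2), C3a to C7a, with the hydroxyl on C6 and bromine or formyl on C7. Ring A is the phenol ring and ring B the benzodioxane arene. The CIP descriptor at the methine changes along the route only because substituent priorities change; its spatial arrangement is fixed from step 9 onward.

Step 1
Reactants: 1 3-methylbut-2-en-1-ol
Product: 3 [(2R)-3,3-dimethyloxiran-2-yl]methyl 4-methylbenzenesulfonate, via (2R)-3,3-dimethylglycidol 2 (not isolated)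
Conditions: Ti(OiPr)4 (5 mol%), D-(−)-diisopropyl tartrate (7 mol%), t-BuOOH, 4 Å molecular sieves, CH2Cl2, −20 °C; then P(OMe)3; then TsCl, Et3N, DMAP (catalytic), −10 °C
Reagents that add atoms: tert-butyl hydroperoxide, CC(C)(C)OO; 4-methylbenzenesulfonyl chloride, Cc1ccc(cc1)S(Cl)(=O)=O
Why: Sharpless asymmetric epoxidation of a primary allylic alcohol, in which the D-(−)-tartrate catalyst delivers oxygen to the alkene face that gives the 2R epoxide (the L-tartrate gives 2S in this series), followed by sulfonylation of the water-soluble epoxy alcohol in the same flask so that it need not be isolated.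

Step 2
Reactants: 4 3-bromo-2-hydroxy-5-methylbenzaldehyde
Product: 5 3-bromo-5-methyl-2-(prop-2-en-1-yloxy)benzaldehyde
Conditions: allyl bromide, K2CO3, DMF, 50 °C
Reagents that add atoms: allyl bromide (3-bromoprop-1-ene), C=CCBr
Why: Williamson O-allylation of the phenol, giving an ether that survives peracid, base and alkylation, cannot migrate between the two catechol oxygens and is later removed under neutral palladium catalysis.

Step 3
Reactants: 5 3-bromo-5-methyl-2-(prop-2-en-1-yloxy)benzaldehyde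
Product: 7 3-bromo-5-methyl-2-(prop-2-en-1-yloxy)phenol, via aryl formate 6 (not isolated)
Conditions: mCPBA, CH2Cl2, rt; then K2CO3 (catalytic), MeOH, 0 °C
Reagents that add atoms: 3-chloroperoxybenzoic acid (mCPBA), OOC(=O)c1cccc(Cl)c1
Why: Baeyer–Villiger (Dakin-type) oxidation in which the ortho alkoxy group promotes aryl migration to the aryl formate, which mild methanolysis cleaves to the phenol, while the monosubstituted allyl alkene reacts with the peracid far more slowly than the aldehyde.

Step 4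
Reactants: 7 3-bromo-5-methyl-2-(prop-2-en-1-yloxy)phenol; 3 [(2R)-3,3-dimethyloxiran-2-yl]methyl 4-methylbenzenesulfonate
Product: 8 (2R)-2-{[3-bromo-5-methyl-2-(prop-2-en-1-yloxy)phenoxy]methyl}-3,3-dimethyloxirane
Conditions: Cs2CO3, DMF, 40 °C
Reagents that add atoms: none
Why: SN2 O-alkylation of the caesium phenoxide at the primary sulfonate carbon, which places the CH2 on the oxygen remote from bromine and leaves the epoxide stereocentre untouched.

Step 5
Reactants: 8 (2R)-2-{[3-bromo-5-methyl-2-(prop-2-en-1-yloxy)phenoxy]methyl}-3,3-dimethyloxirane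
Product: 10 2-[(2S)-8-bromo-6-methyl-2,3-dihydro-1,4-benzodioxin-2-yl]propan-2-ol, via free phenol 9 (not isolated)
Conditions: Pd(PPh3)4 (3 mol%), K2CO3, MeOH, rt, then 50 °C
Reagents that add atoms: none
Why: Zerovalent palladium ionises the aryl allyl ether (Tsuji–Trost deallylation with methoxide as allyl acceptor) and the phenoxide set free opens the epoxide by 6-exo-tet attack at the secondary carbon with inversion (2R epoxide to 2S benzodioxane), base favouring this mode over 7-endo attack at the tertiary carbon and the aryl bromide being inert to this catalyst at 50 °C.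

Step 6
Reactants: 10 2-[(2S)-8-bromo-6-methyl-2,3-dihydro-1,4-benzodioxin-2-yl]propan-2-ol
Product: 11 2-[(2S)-6-methyl-8-(4,4,5,5-tetramethyl-1,3,2-dioxaborolan-2-yl)-2,3-dihydro-1,4-benzodioxin-2-yl]propan-2-ol
Conditions: B2pin2, Pd(dppf)Cl2 (5 mol%), KOAc, 1,4-dioxane, 90 °C
Reagents that add atoms: bis(pinacolato)diboron, CC1(C)OB(OC1(C)C)B1OC(C)(C)C(C)(C)O1
Why: Miyaura borylation of the aryl bromide, which tolerates the free tertiary alcohol and the aryl ethers.

Step 7
Reactants: 12 2-bromo-3-hydroxybenzaldehyde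
Product: 13 2-bromo-3-[tri(propan-2-yl)silyloxy]benzaldehyde
Conditions: iPr3SiCl, imidazole, DMF, rt
Reagents that add atoms: chlorotri(propan-2-yl)silane, CC(C)[Si](Cl)(C(C)C)C(C)C
Why: Silylation of the phenol gives a hindered silyl ether that should withstand the ylide, the mildly basic aqueous conjugate addition, the lithium amide and the organocerium reagent and is removed by fluoride without acid.

Step 8
Reactants: 13 2-bromo-3-[tri(propan-2-yl)silyloxy]benzaldehyde; 14 methyl (triphenyl-λ5-phosphanylidene)acetate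
Product: 15 methyl (2E)-3-{2-bromo-3-[tri(propan-2-yl)silyloxy]phenyl}prop-2-enoate
Conditions: toluene, 80 °C
Reagents that add atoms: none
Why: Wittig olefination with a stabilised ylide, which gives the (E)-enoate.

Step 9
Reactants: 15 methyl (2E)-3-{2-bromo-3-[tri(propan-2-yl)silyloxy]phenyl}prop-2-enoate; 11 2-[(2S)-6-methyl-8-(4,4,5,5-tetramethyl-1,3,2-dioxaborolan-2-yl)-2,3-dihydro-1,4-benzodioxin-2-yl]propan-2-ol
Product: 16 methyl (3R)-3-{2-bromo-3-[tri(propan-2-yl)silyloxy]phenyl}-3-[(3S)-3-(2-hydroxypropan-2-yl)-7-methyl-2,3-dihydro-1,4-benzodioxin-5-yl]propanoate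
Conditions: [RhCl(C2H4)2]2 (2.5 mol%), (1S,4S)-2,5-diphenylbicyclo[2.2.2]octa-2,5-diene (5.5 mol%), KOH (0.3 equiv), 1,4-dioxane/H2O (10:1), 50 °C
Reagents that add atoms: none
Why: Rhodium-catalysed asymmetric 1,4-addition of an arylboron reagent to a β-aryl enoate (Hayashi–Miyaura reaction), which tolerates the aryl bromide and the free hydroxyl and in which the chiral diene controls the face of aryl–rhodium insertion, the (S,S)-ligand being predicted by the usual quadrant model to add to the Si face of C3 and give 3R (the antipodal ligand is equally available should the sense prove opposite), while the minor C3 epimer is a diastereomer and can be separated.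

Step 10
Reactants: 16 methyl (3R)-3-{2-bromo-3-[tri(propan-2-yl)silyloxy]phenyl}-3-[(3S)-3-(2-hydroxypropan-2-yl)-7-methyl-2,3-dihydro-1,4-benzodioxin-5-yl]propanoate
Product: 19 methyl 2-[(S)-{2-bromo-3-[tri(propan-2-yl)silyloxy]phenyl}{(3S)-3-(2-hydroxypropan-2-yl)-7-methyl-2,3-dihydro-1,4-benzodioxin-5-yl}methyl]prop-2-enoate, via Mannich base 17 (not isolated), via trimethylammonium iodide 18 (not isolated)
Conditions: LiN(iPr)2 (2.2 equiv), THF, −78 °C; CH2=NMe2+ I−, −78 °C to rt; aqueous work-up; crude material: MeI, MeOH, rt; then DBU, CH2Cl2, rt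
Reagents that add atoms: Eschenmoser's salt (N,N-dimethylmethaniminium iodide), C=[N+](C)C.[I-]
Why: Aminomethylation of the ester enolate with Eschenmoser's salt (Mannich reaction), N-methylation and elimination of trimethylamine install the α-methylene group, and because only the α-carbon is deprotonated the neighbouring diaryl methine keeps its configuration.

Step 11
Reactants: 19 methyl 2-[(S)-{2-bromo-3-[tri(propan-2-yl)silyloxy]phenyl}{(3S)-3-(2-hydroxypropan-2-yl)-7-methyl-2,3-dihydro-1,4-benzodioxin-5-yl}methyl]prop-2-enoate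
Product: 21 3-[(R)-{2-bromo-3-[tri(propan-2-yl)silyloxy]phenyl}{(3S)-3-(2-hydroxypropan-2-yl)-7-methyl-2,3-dihydro-1,4-benzodioxin-5-yl}methyl]-2-methylbut-3-en-2-ol, via methyl ketone 20 (not isolated)
Conditions: MeLi (5 equiv), CeCl3 (anhydrous, 5 equiv), THF, −78 °C to 0 °C; aqueous NH4Cl
Reagents that add atoms: methyllithium, [Li]C
Why: Double 1,2-addition of the weakly basic, oxophilic organocerium reagent to the ester through the methyl ketone, which avoids conjugate addition to the acrylate or enone, enolisation and bromine–metal exchange.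

Step 12
Reactants: 21 3-[(R)-{2-bromo-3-[tri(propan-2-yl)silyloxy]phenyl}{(3S)-3-(2-hydroxypropan-2-yl)-7-methyl-2,3-dihydro-1,4-benzodioxin-5-yl}methyl]-2-methylbut-3-en-2-ol
Product: 22 2-bromo-3-{(1R)-2-(2-hydroxypropan-2-yl)-1-[(3S)-3-(2-hydroxypropan-2-yl)-7-methyl-2,3-dihydro-1,4-benzodioxin-5-yl]prop-2-en-1-yl}phenol
Conditions: Bu4NF, THF, 0 °C; aqueous NH4Cl
Reagents that add atoms: none
Why: Fluoride cleavage of the aryl silyl ether under non-acidic conditions, which spares the acid-sensitive tertiary allylic alcohol.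

Step 13
Reactants: 22 2-bromo-3-{(1R)-2-(2-hydroxypropan-2-yl)-1-[(3S)-3-(2-hydroxypropan-2-yl)-7-methyl-2,3-dihydro-1,4-benzodioxin-5-yl]prop-2-en-1-yl}phenol
Product: 23 (1R)-7-bromo-1-[(3S)-3-(2-hydroxypropan-2-yl)-7-methyl-2,3-dihydro-1,4-benzodioxin-5-yl]-2-(propan-2-ylidene)-2,3-dihydro-1H-inden-6-ol
Conditions: Pd(PPh3)4 (5 mol%), Et3B (0.5 equiv), degassed THF (0.02 M), 50 °C
Reagents that add atoms: none
Why: Et3B turns the allylic hydroxyl into a borate leaving group, zerovalent palladium ionises it to a 1,1-dimethyl-2-(diarylmethyl) π-allyl complex, and the phenol, deprotonated by the hydroxyborate released, attacks the CH2 terminus through C3a before tautomerisation restores the phenol (an intramolecular Tsuji–Trost C-allylation, that is a palladium-catalysed Friedel–Crafts-type allylic alkylation of a phenol). The closest known reaction types are the palladium-catalysed intramolecular para-C-allylation of meta-tethered phenols and the Et3B-promoted C-allylation of phenols and naphthols with free allylic alcohols, tertiary ones included. The cyclopentane closes by attack of a nucleophile tethered to the central allyl carbon on an allyl terminus (formally 5-exo-tet on the σ-allyl form), the same closure that ends trimethylenemethane cyclopentannulations. No stereocentre is formed, and C1 lies outside the allyl system and keeps its configuration. Site selectivity rests on the substrate: C7 carries bromine, so C3a is the only activated carbon within reach; O-allylation would need a meta-bridged seven-membered ring; the neutral ring B and the non-allylic tertiary alcohol do not react because no free cation is formed; and attack at the unhindered CH2 terminus instead of CMe2 leaves the tetrasubstituted C2=CMe2 alkene. The aryl bromide is expected to survive because oxidative addition into a doubly ortho-substituted, electron-rich C–Br bond is slow with PPh3 at 50 °C.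

Step 14
Reactants: 23 (1R)-7-bromo-1-[(3S)-3-(2-hydroxypropan-2-yl)-7-methyl-2,3-dihydro-1,4-benzodioxin-5-yl]-2-(propan-2-ylidene)-2,3-dihydro-1H-inden-6-ol
Product: 25 (1S)-6-hydroxy-1-[(3S)-3-(2-hydroxypropan-2-yl)-7-methyl-2,3-dihydro-1,4-benzodioxin-5-yl]-2-(propan-2-ylidene)-2,3-dihydro-1H-indene-7-carbaldehyde (diaporindene H), via trilithiated aryllithium 24 (not isolated)
Conditions: MeLi (2.2 equiv), THF, −78 °C; t-BuLi (2.1 equiv), −78 °C; DMF, −78 °C to 0 °C; aqueous NH4Cl
Reagents that add atoms: N,N-dimethylformamide, CN(C)C=O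
Why: After deprotonation of both hydroxyls, bromine–lithium exchange with t-BuLi at −78 °C, which is much faster than deprotonation at C1 or C3, gives the aryllithium that DMF formylates (Bouveault formylation) to the salicylaldehyde without touching any bond to a stereocentre.

Compound list
1 | 3-methylbut-2-en-1-ol | CC(C)=CCO | starting material
2 | [(2R)-3,3-dimethyloxiran-2-yl]methanol | OC[C@H]1OC1(C)C | intermediate
3 | [(2R)-3,3-dimethyloxiran-2-yl]methyl 4-methylbenzenesulfonate | Cc1ccc(cc1)S(=O)(=O)OC[C@H]1OC1(C)C | intermediate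
4 | 3-bromo-2-hydroxy-5-methylbenzaldehyde | Cc1cc(Br)c(O)c(C=O)c1 | starting material
5 | 3-bromo-5-methyl-2-(prop-2-en-1-yloxy)benzaldehyde | Cc1cc(Br)c(OCC=C)c(C=O)c1 | intermediate
6 | 3-bromo-5-methyl-2-(prop-2-en-1-yloxy)phenyl formate | Cc1cc(Br)c(OCC=C)c(OC=O)c1 | intermediate
7 | 3-bromo-5-methyl-2-(prop-2-en-1-yloxy)phenol | Cc1cc(Br)c(OCC=C)c(O)c1 | intermediate
8 | (2R)-2-{[3-bromo-5-methyl-2-(prop-2-en-1-yloxy)phenoxy]methyl}-3,3-dimethyloxirane | Cc1cc(Br)c(OCC=C)c(OC[C@H]2OC2(C)C)c1 | intermediate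
9 | 2-bromo-6-{[(2R)-3,3-dimethyloxiran-2-yl]methoxy}-4-methylphenol | Cc1cc(Br)c(O)c(OC[C@H]2OC2(C)C)c1 | intermediate
10 | 2-[(2S)-8-bromo-6-methyl-2,3-dihydro-1,4-benzodioxin-2-yl]propan-2-ol | Brc1cc(C)cc2c1O[C@H](C(C)(C)O)CO2 | intermediate
11 | 2-[(2S)-6-methyl-8-(4,4,5,5-tetramethyl-1,3,2-dioxaborolan-2-yl)-2,3-dihydro-1,4-benzodioxin-2-yl]propan-2-ol | CC1(C)OB(OC1(C)C)c1cc(C)cc2c1O[C@H](C(C)(C)O)CO2 | intermediate
12 | 2-bromo-3-hydroxybenzaldehyde | O=Cc1cccc(O)c1Br | starting material
13 | 2-bromo-3-[tri(propan-2-yl)silyloxy]benzaldehyde | O=Cc1cccc(O[Si](C(C)C)(C(C)C)C(C)C)c1Br | intermediate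
14 | methyl (triphenyl-λ5-phosphanylidene)acetate | COC(=O)C=P(c1ccccc1)(c1ccccc1)c1ccccc1 | starting material
15 | methyl (2E)-3-{2-bromo-3-[tri(propan-2-yl)silyloxy]phenyl}prop-2-enoate | COC(=O)/C=C/c1cccc(O[Si](C(C)C)(C(C)C)C(C)C)c1Br | intermediate
16 | methyl (3R)-3-{2-bromo-3-[tri(propan-2-yl)silyloxy]phenyl}-3-[(3S)-3-(2-hydroxypropan-2-yl)-7-methyl-2,3-dihydro-1,4-benzodioxin-5-yl]propanoate | COC(=O)C[C@@H](c1cccc(O[Si](C(C)C)(C(C)C)C(C)C)c1Br)c1cc(C)cc2c1O[C@H](C(C)(C)O)CO2 | intermediate
17 | methyl (3R)-3-{2-bromo-3-[tri(propan-2-yl)silyloxy]phenyl}-2-[(dimethylamino)methyl]-3-[(3S)-3-(2-hydroxypropan-2-yl)-7-methyl-2,3-dihydro-1,4-benzodioxin-5-yl]propanoate (both C2 epimers) | COC(=O)C(CN(C)C)[C@@H](c1cccc(O[Si](C(C)C)(C(C)C)C(C)C)c1Br)c1cc(C)cc2c1O[C@H](C(C)(C)O)CO2 | intermediate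
18 | N-methyl quaternary ammonium iodide of 17 (CH2NMe3+ I− in place of CH2NMe2) | COC(=O)C(C[N+](C)(C)C)[C@@H](c1cccc(O[Si](C(C)C)(C(C)C)C(C)C)c1Br)c1cc(C)cc2c1O[C@H](C(C)(C)O)CO2.[I-] | intermediate
19 | methyl 2-[(S)-{2-bromo-3-[tri(propan-2-yl)silyloxy]phenyl}{(3S)-3-(2-hydroxypropan-2-yl)-7-methyl-2,3-dihydro-1,4-benzodioxin-5-yl}methyl]prop-2-enoate | C=C(C(=O)OC)[C@@H](c1cccc(O[Si](C(C)C)(C(C)C)C(C)C)c1Br)c1cc(C)cc2c1O[C@H](C(C)(C)O)CO2 | intermediate
20 | 3-[(S)-{2-bromo-3-[tri(propan-2-yl)silyloxy]phenyl}{(3S)-3-(2-hydroxypropan-2-yl)-7-methyl-2,3-dihydro-1,4-benzodioxin-5-yl}methyl]but-3-en-2-one | C=C(C(C)=O)[C@@H](c1cccc(O[Si](C(C)C)(C(C)C)C(C)C)c1Br)c1cc(C)cc2c1O[C@H](C(C)(C)O)CO2 | intermediate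
21 | 3-[(R)-{2-bromo-3-[tri(propan-2-yl)silyloxy]phenyl}{(3S)-3-(2-hydroxypropan-2-yl)-7-methyl-2,3-dihydro-1,4-benzodioxin-5-yl}methyl]-2-methylbut-3-en-2-ol | C=C([C@@H](c1cccc(O[Si](C(C)C)(C(C)C)C(C)C)c1Br)c1cc(C)cc2c1O[C@H](C(C)(C)O)CO2)C(C)(C)O | intermediate
22 | 2-bromo-3-{(1R)-2-(2-hydroxypropan-2-yl)-1-[(3S)-3-(2-hydroxypropan-2-yl)-7-methyl-2,3-dihydro-1,4-benzodioxin-5-yl]prop-2-en-1-yl}phenol | C=C([C@@H](c1cccc(O)c1Br)c1cc(C)cc2c1O[C@H](C(C)(C)O)CO2)C(C)(C)O | intermediate
23 | (1R)-7-bromo-1-[(3S)-3-(2-hydroxypropan-2-yl)-7-methyl-2,3-dihydro-1,4-benzodioxin-5-yl]-2-(propan-2-ylidene)-2,3-dihydro-1H-inden-6-ol | CC(C)=C1Cc2ccc(O)c(Br)c2[C@H]1c1cc(C)cc2c1O[C@H](C(C)(C)O)CO2 | intermediate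
24 | trilithium species of 23 (C7–Li, lithium phenoxide, lithium alkoxide) | CC(C)=C1Cc2ccc(O[Li])c([Li])c2[C@H]1c1cc(C)cc2c1O[C@H](C(C)(C)O[Li])CO2 | intermediate
25 | (1S)-6-hydroxy-1-[(3S)-3-(2-hydroxypropan-2-yl)-7-methyl-2,3-dihydro-1,4-benzodioxin-5-yl]-2-(propan-2-ylidene)-2,3-dihydro-1H-indene-7-carbaldehyde (diaporindene H) | CC(C)=C1Cc2ccc(O)c(C=O)c2[C@H]1c1cc(C)cc2c1O[C@H](C(C)(C)O)CO2 | target

Total step count: 14. Longest linear sequence: 11 steps (from 4 through steps 2 to 6 and 9 to 14).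

Steps most likely to fail

Step 13. Ionisation of the hindered tertiary allylic alcohol may be too slow under borane activation, or the π-allyl intermediate may lose a β-hydrogen from a methyl group and collapse to a 1,3-diene before C3a attacks; slow turnover would also give the catalyst time to insert into the C–Br bond. The fallback replaces direct alcohol activation by a carbonate leaving group that ionises under neutral conditions; it sets out from 21 and comes back at 23. Both tertiary hydroxyls of 21 are converted with LiN(SiMe3)2 and ClCO2Me (THF, −78 to 0 °C) into the bis(methyl carbonate) F1. Bu4NF buffered with AcOH then removes the silyl group to give the phenol bis(methyl carbonate) F2. Pd2(dba)3 and PPh3 in CH2Cl2 at rt ionise only the allylic carbonate, the methoxide released deprotonates the phenol, and the same C3a attack gives the cyclised side-chain carbonate F3. K2CO3 in MeOH at 40 °C cleaves the remaining carbonate to 23.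

Step 9. Transmetalation and insertion may be slow with an ortho-alkoxy arylboronate and an ortho-bromo cinnamate, so that protodeboronation consumes the boron reagent, and the sense or level of facial discrimination may be inadequate. The fallback sets C1 with a covalently bound auxiliary; it sets out from 13 and 10 and comes back at 16. Horner–Wadsworth–Emmons olefination of 13 with diethyl {2-oxo-2-[(4S)-2-oxo-4-phenyl-1,3-oxazolidin-3-yl]ethyl}phosphonate (LiCl, iPr2NEt, MeCN) gives the (E)-N-enoyl oxazolidinone F4. Bromide 10 is converted (MeMgBr, then t-BuLi at −78 °C, then MgBr2·OEt2) into the aryl Grignard reagent F5. Copper-mediated 1,4-addition of F5 to F4 (CuBr·SMe2, THF/Me2S, −40 °C) should occur on the C3 face of the magnesium-chelated s-cis imide remote from the 4-phenyl group and give the (3R)-imide F6. MeOMgBr in MeOH/CH2Cl2 at 0 °C transesterifies F6 to 16 and releases the auxiliary.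

Step 14. Bromine–lithium exchange on the electron-rich, doubly flanked dianion may be incomplete, the aryllithium may be protonated before it meets DMF, and deprotonation at the doubly benzylic C1 would erode its configuration. The fallback avoids organolithium reagents; it sets out from 23 and comes back at 25. Palladium-catalysed methoxycarbonylation (Pd(OAc)2, Xantphos, CO (1 atm), Et3N, MeOH/DMF, 80 °C) gives the methyl salicylate F7. LiAlH4 (THF, 0 °C) reduces it to the salicyl alcohol F8. MnO2 (CH2Cl2, rt) oxidises the benzylic alcohol selectively to 25.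

Further compounds
F1 | step 13 | bis(methyl carbonate) of 21 (both tertiary hydroxyls as OCO2Me, silyl ether retained) | C=C([C@@H](c1cccc(O[Si](C(C)C)(C(C)C)C(C)C)c1Br)c1cc(C)cc2c1O[C@H](C(C)(C)OC(=O)OC)CO2)C(C)(C)OC(=O)OC
F2 | step 13 | bis(methyl carbonate) of 22 (free phenol) | C=C([C@@H](c1cccc(O)c1Br)c1cc(C)cc2c1O[C@H](C(C)(C)OC(=O)OC)CO2)C(C)(C)OC(=O)OC
F3 | step 13 | side-chain methyl carbonate of 23 | CC(C)=C1Cc2ccc(O)c(Br)c2[C@H]1c1cc(C)cc2c1O[C@H](C(C)(C)OC(=O)OC)CO2
F4 | step 9 | (4S)-3-[(2E)-3-{2-bromo-3-[tri(propan-2-yl)silyloxy]phenyl}prop-2-enoyl]-4-phenyl-1,3-oxazolidin-2-one | O=C(/C=C/c1cccc(O[Si](C(C)C)(C(C)C)C(C)C)c1Br)N1C(=O)OC[C@@H]1c1ccccc1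
F5 | step 9 | bromomagnesium 2-[(2S)-8-(bromomagnesio)-6-methyl-2,3-dihydro-1,4-benzodioxin-2-yl]propan-2-olate | Cc1cc([Mg]Br)c2O[C@H](C(C)(C)O[Mg]Br)COc2c1
F6 | step 9 | (4S)-3-[(3R)-3-{2-bromo-3-[tri(propan-2-yl)silyloxy]phenyl}-3-[(3S)-3-(2-hydroxypropan-2-yl)-7-methyl-2,3-dihydro-1,4-benzodioxin-5-yl]propanoyl]-4-phenyl-1,3-oxazolidin-2-one | O=C(C[C@@H](c1cccc(O[Si](C(C)C)(C(C)C)C(C)C)c1Br)c1cc(C)cc2c1O[C@H](C(C)(C)O)CO2)N1C(=O)OC[C@@H]1c1ccccc1
F7 | step 14 | methyl (1S)-6-hydroxy-1-[(3S)-3-(2-hydroxypropan-2-yl)-7-methyl-2,3-dihydro-1,4-benzodioxin-5-yl]-2-(propan-2-ylidene)-2,3-dihydro-1H-indene-7-carboxylate | CC(C)=C1Cc2ccc(O)c(C(=O)OC)c2[C@H]1c1cc(C)cc2c1O[C@H](C(C)(C)O)CO2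
F8 | step 14 | (1S)-7-(hydroxymethyl)-1-[(3S)-3-(2-hydroxypropan-2-yl)-7-methyl-2,3-dihydro-1,4-benzodioxin-5-yl]-2-(propan-2-ylidene)-2,3-dihydro-1H-inden-6-ol | CC(C)=C1Cc2ccc(O)c(CO)c2[C@H]1c1cc(C)cc2c1O[C@H](C(C)(C)O)CO2
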